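**Retrosynthetic overview**

1. The target is traced back, by acid removal of a MOM acetal and a silyl ether, to a protected diaryl ether. This is cut at the ring A C6–O bond (Ullmann) into a MOM-protected methyl 2-bromobenzoate and a hindered ring B phenol. Ring A is bought aromatic as 3-bromo-5-methylphenol and gets its ester by directed ortho-metalation.
2. Feature used: ring B has oxygens on C1' and C4' in a para (hydroquinone) relation, the prenyloxy group on C6' next to C1', the CH2OH carbon on C2' and hydrogens on C3' and C5'. This is the pattern encoded in a 3-alkoxy-4-oxy-4-(2-propenyl)cyclobutenone.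
3. Ring B is opened at C3'–C4' (retro-6π to a dienylketene, then 4π closure) to a 4-silyloxy-3-prenyloxy-4-alkenylcyclobutenone. The C1' oxygen is carried as a triethylsilyl ether, so only the C4' hydroxyl is free after ring expansion.
4. The cyclobutenone comes from the prenyl semisquarate and 2-lithio-3-silyloxypropene; the semisquarate comes from diprenyl squarate and that from squaric acid.
5. Ring order: the four-membered ring is bought (squaric acid); ring B is the only ring built (step 7); rings A and B are then joined through oxygen (step 12).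

Key step: step 7

Assumption: the target has no stereocentre (the carbinol centres of 7, 8, 11 and 12 are racemic and vanish later); squaric acid, prenyl bromide, 2-bromoprop-2-en-1-ol and 3-bromo-5-methylphenol are taken as commercial; "prenyl" means 3-methylbut-2-en-1-yl.

**Route**

Step 1
Reactants: 1 2-bromoprop-2-en-1-ol
Product: 2 [(2-bromoprop-2-en-1-yl)oxy](tert-butyl)dimethylsilane
Conditions: TBSCl, imidazole, CH2Cl2, 0 °C to rt
Reagents that add atoms: tert-butyldimethylsilyl chloride (TBSCl), CC(C)(C)[Si](C)(C)Cl
Why: Imidazole-promoted silyl ether formation on a primary allylic alcohol, with the vinyl bromide inert.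

Step 2
Reactants: 3 squaric acid
Product: 4 disilver squarate (Ag2C4O4)
Conditions: AgNO3 (2 equiv), H2O, rt, dark; filter, wash, dry in vacuo
Reagents that add atoms: silver nitrate, [Ag+].[O-][N+](=O)[O-]
Why: Salt metathesis in which the sparingly soluble disilver salt of the strongly acidic squaric acid precipitates and serves as the classical O-nucleophile form of squarate.

Step 3
Reactants: 4 disilver squarate; 5 prenyl bromide (1-bromo-3-methylbut-2-ene)
Product: 6 3,4-bis[(3-methylbut-2-en-1-yl)oxy]cyclobut-3-ene-1,2-dione (diprenyl squarate)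
Conditions: 5 (2.1 equiv), Et2O, 0 °C to rt, dark; filter off AgBr
Reagents that add atoms: none
Why: Silver-assisted O-alkylation of the squarate salt by a reactive allylic bromide in a non-ionising solvent should give the 1,2-diester, driven by precipitation of AgBr, with the primary prenyl ester as the preferred allylic isomer.

Step 4
Reactants: 6 diprenyl squarate
Product: 7 rac-4-hydroxy-2,3-bis[(3-methylbut-2-en-1-yl)oxy]cyclobut-2-en-1-one
Conditions: LiAlH(OtBu)3 (1.05 equiv), THF, −78 to −20 °C; then H2O
Reagents that add atoms: none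
Why: Chemoselective 1,2-reduction in which the bulky mild hydride adds once to one of the two equivalent carbonyls and the resulting aluminium alkoxide blocks a second addition, the new carbinol centre being racemic and removed in step 5.

Step 5
Reactants: 7 rac-4-hydroxy-2,3-bis(prenyloxy)cyclobut-2-en-1-one
Product: 9 3-[(3-methylbut-2-en-1-yl)oxy]cyclobut-3-ene-1,2-dione (prenyl semisquarate), via the trifluoroacetate 8 (not isolated)
Conditions: (CF3CO)2O (1.2 equiv), Et2O, −78 to 0 °C; then aq NaHCO3
Reagents that add atoms: none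
Why: Anhydride-induced allylic transposition of a 4-hydroxy-2,3-dialkoxycyclobutenone to a 3-alkoxycyclobutenedione, in which the trifluoroacetate ionises with help from the alkoxy groups and the O-prenyl oxocarbenium end is dealkylated by trifluoroacetate under cold non-aqueous conditions that spare the remaining vinylogous ester.

Step 6
Reactants: 2 [(2-bromoprop-2-en-1-yl)oxy](tert-butyl)dimethylsilane; 9 prenyl semisquarate
Product: 12 rac-4-[3-(tert-butyldimethylsilyloxy)prop-1-en-2-yl]-3-[(3-methylbut-2-en-1-yl)oxy]-4-(triethylsilyloxy)cyclobut-2-en-1-one, via the vinyllithium 10 (not isolated), via the lithium alkoxide 11 (not isolated)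
Conditions: 2, t-BuLi (2.0 equiv per 2), Et2O, −78 °C; cannulate into 9, THF, −78 °C; then TESOTf, −78 to −40 °C; aq NaHCO3
Reagents that add atoms: triethylsilyl trifluoromethanesulfonate (TESOTf), CC[Si](CC)(CC)OS(=O)(=O)C(F)(F)F
Why: Bromine–lithium exchange gives vinyllithium 10, which adds 1,2 at −78 °C to the ketone-like carbonyl of 9 next to the alkoxy-bearing carbon (the other carbonyl is deactivated as a vinylogous ester), and the tertiary lithium alkoxide 11 is silylated in the flask by the triflate, the new quaternary carbinol centre being racemic and lost on aromatisation.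

Step 7
Reactants: 12 rac-4-[3-(tert-butyldimethylsilyloxy)prop-1-en-2-yl]-3-(prenyloxy)-4-(triethylsilyloxy)cyclobut-2-en-1-one
Product: 15 3-[(tert-butyldimethylsilyloxy)methyl]-5-[(3-methylbut-2-en-1-yl)oxy]-4-(triethylsilyloxy)phenol, via the dienylketene 13 (not isolated), via the cyclohexa-2,4-dienone 14 (not isolated)
Conditions: degassed toluene (0.02 M), about 105 °C, argon
Reagents that add atoms: none
Why: Heating effects a thermal conrotatory 4π electrocyclic opening of the C1–C4 bond in which the donor silyloxy group rotates outward, so the 2-propenyl group turns inward and lies cis to the ketene in dienylketene 13. A thermal 6π electrocyclisation then joins the ketene carbon (future C4') to the CH2 terminus (future C3'), closing ring B as cyclohexa-2,4-dienone 14 in a six-membered electrocyclic ring closure, and enolisation gives phenol 15 irreversibly. The closest known reaction type is the thermal ring expansion of squarate-derived 4-alkenyl-4-hydroxy- and 4-silyloxycyclobutenones to hydroquinones and their mono-ethers. No stereocentre is formed; the racemic carbinol carbon of 12 becomes aromatic C1'. The step needs ring opening to outrun a [3,3] shift of the prenyl vinylogous ester and electrocyclisation to outrun capture of the ketene: the oxygen-donor substituents should lower the opening barrier to about 100 °C, where a gem-dimethyl-terminated allyl vinyl ether is still inert, and dilution, degassing and exclusion of protic nucleophiles leave the cis-alkene as the only partner of the ketene. The positions of all four ring B substituents follow from the connectivity of 12, so no regioselectivity problem arises.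

Step 8
Reactants: 15 3-[(tert-butyldimethylsilyloxy)methyl]-5-(prenyloxy)-4-(triethylsilyloxy)phenol
Product: 16 tert-butyl({5-methoxy-3-[(3-methylbut-2-en-1-yl)oxy]-2-(triethylsilyloxy)phenyl}methoxy)dimethylsilane
Conditions: MeOH, PPh3, DIAD, THF, 0 °C to rt
Reagents that add atoms: methanol, CO
Why: Mitsunobu etherification of the only free and unhindered phenol with methanol under neutral conditions, which avoids base-induced migration or loss of the aryl triethylsilyl ether.

Step 9
Reactants: 16 the methyl ether from step 8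
Product: 17 2-[(tert-butyldimethylsilyloxy)methyl]-4-methoxy-6-[(3-methylbut-2-en-1-yl)oxy]phenol
Conditions: TBAF (1.05 equiv), AcOH (1.1 equiv), THF, 0 °C
Reagents that add atoms: none
Why: Chemoselective desilylation in which fluoride cleaves the aryl silyl ether (phenoxide leaving group) much faster than the primary alkyl silyl ether, while the acetic acid buffer keeps the freed phenol protonated so that it cannot attack the neighbouring silyl ether.

Step 10
Reactants: 18 3-bromo-5-methylphenol
Product: 19 1-bromo-3-(methoxymethoxy)-5-methylbenzene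
Conditions: MOMCl, iPr2NEt, CH2Cl2, 0 °C to rt
Reagents that add atoms: chloromethyl methyl ether (MOMCl), COCCl
Why: Base-mediated O-alkylation of the phenol gives the MOM acetal, which protects the phenol and directs the next metalation.

Step 11
Reactants: 19 1-bromo-3-(methoxymethoxy)-5-methylbenzene
Product: 21 methyl 2-bromo-6-(methoxymethoxy)-4-methylbenzoate, via the aryllithium 20 (not isolated)
Conditions: LiN(iPr)2 (1.1 equiv), THF, −78 °C; then ClCO2Me (inverse addition), −78 °C to rt
Reagents that add atoms: methyl chloroformate, COC(=O)Cl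
Why: Directed ortho-metalation in which the amide base removes the most acidic proton, the one between bromine and the coordinating MOM ether, without bromine–lithium exchange, and the aryllithium is held at −78 °C to avoid aryne formation before acylation.

Step 12
Reactants: 17 2-[(tert-butyldimethylsilyloxy)methyl]-4-methoxy-6-(prenyloxy)phenol; 21 methyl 2-bromo-6-(methoxymethoxy)-4-methylbenzoate
Product: 22 methyl 2-{2-[(tert-butyldimethylsilyloxy)methyl]-4-methoxy-6-[(3-methylbut-2-en-1-yl)oxy]phenoxy}-6-(methoxymethoxy)-4-methylbenzoate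
Conditions: CuI (20 mol %), picolinic acid (40 mol %), K3PO4 (2 equiv), DMSO, 4 Å sieves, 90 °C, argon
Reagents that add atoms: none
Why: Ligand-accelerated Ullmann diaryl ether synthesis in which the ortho ester activates the aryl bromide toward the copper phenoxide and the picolinic acid/K3PO4/DMSO system is suited to ortho-substituted phenols, while silyl ether, MOM acetal, prenyl ether and methyl ester should tolerate the weakly basic anhydrous medium.

Step 13
Reactants: 22 the protected diaryl ether
Product: 23 methyl 2-hydroxy-6-{2-(hydroxymethyl)-4-methoxy-6-[(3-methylbut-2-en-1-yl)oxy]phenoxy}-4-methylbenzoate (target)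
Conditions: HCl (about 0.3 M) in MeOH/THF, 0 °C to rt, monitored; aq NaHCO3 quench
Reagents that add atoms: none
Why: Acid-catalysed methanolysis cleaves the MOM acetal through the methoxymethyl oxocarbenium ion and solvolyses the primary silyl ether, both of which should be much faster than ionisation of the aryl prenyl ether, and methanol as solvent keeps the ester as the methyl ester and disfavours eight-membered lactonisation.

**Compound list**

1 | 2-bromoprop-2-en-1-ol | C=C(Br)CO | starting material
2 | [(2-bromoprop-2-en-1-yl)oxy](tert-butyl)dimethylsilane | C=C(Br)CO[Si](C)(C)C(C)(C)C | intermediate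
3 | squaric acid (3,4-dihydroxycyclobut-3-ene-1,2-dione) | O=C1C(O)=C(O)C1=O | starting material
4 | disilver squarate, Ag2C4O4 | [Ag+].[Ag+].[O-]C1=C([O-])C(=O)C1=O | intermediate
5 | prenyl bromide (1-bromo-3-methylbut-2-ene) | CC(C)=CCBr | starting material
6 | 3,4-bis[(3-methylbut-2-en-1-yl)oxy]cyclobut-3-ene-1,2-dione | O=C1C(=O)C(OCC=C(C)C)=C1OCC=C(C)C | intermediate
7 | rac-4-hydroxy-2,3-bis[(3-methylbut-2-en-1-yl)oxy]cyclobut-2-en-1-one | O=C1C(OCC=C(C)C)=C(OCC=C(C)C)C1O | intermediate
8 | rac-2,3-bis[(3-methylbut-2-en-1-yl)oxy]-4-oxocyclobut-2-en-1-yl trifluoroacetate (not isolated) | O=C1C(OCC=C(C)C)=C(OCC=C(C)C)C1OC(=O)C(F)(F)F | intermediate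
9 | 3-[(3-methylbut-2-en-1-yl)oxy]cyclobut-3-ene-1,2-dione (prenyl semisquarate) | O=C1C=C(OCC=C(C)C)C1=O | intermediate
10 | [3-(tert-butyldimethylsilyloxy)prop-1-en-2-yl]lithium (not isolated) | [Li]C(=C)CO[Si](C)(C)C(C)(C)C | intermediate
11 | lithium rac-1-[3-(tert-butyldimethylsilyloxy)prop-1-en-2-yl]-2-[(3-methylbut-2-en-1-yl)oxy]-4-oxocyclobut-2-en-1-olate (not isolated) | [Li+].[O-]C1(C(=C)CO[Si](C)(C)C(C)(C)C)C(OCC=C(C)C)=CC1=O | intermediate
12 | rac-4-[3-(tert-butyldimethylsilyloxy)prop-1-en-2-yl]-3-[(3-methylbut-2-en-1-yl)oxy]-4-(triethylsilyloxy)cyclobut-2-en-1-one | O=C1C=C(OCC=C(C)C)C1(O[Si](CC)(CC)CC)C(=C)CO[Si](C)(C)C(C)(C)C | intermediate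
13 | dienylketene: 5-[(tert-butyldimethylsilyloxy)methyl]-3-[(3-methylbut-2-en-1-yl)oxy]-4-(triethylsilyloxy)hexa-1,3,5-trien-1-one, ketenyl and 2-propenyl groups cis on the central alkene (not isolated) | O=C=C/C(OCC=C(C)C)=C(/O[Si](CC)(CC)CC)C(=C)CO[Si](C)(C)C(C)(C)C | intermediate
14 | 5-[(tert-butyldimethylsilyloxy)methyl]-3-[(3-methylbut-2-en-1-yl)oxy]-4-(triethylsilyloxy)cyclohexa-2,4-dien-1-one (not isolated) | O=C1C=C(OCC=C(C)C)C(O[Si](CC)(CC)CC)=C(CO[Si](C)(C)C(C)(C)C)C1 | intermediate
15 | 3-[(tert-butyldimethylsilyloxy)methyl]-5-[(3-methylbut-2-en-1-yl)oxy]-4-(triethylsilyloxy)phenol | Oc1cc(OCC=C(C)C)c(O[Si](CC)(CC)CC)c(CO[Si](C)(C)C(C)(C)C)c1 | intermediate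
16 | tert-butyl({5-methoxy-3-[(3-methylbut-2-en-1-yl)oxy]-2-(triethylsilyloxy)phenyl}methoxy)dimethylsilane | COc1cc(OCC=C(C)C)c(O[Si](CC)(CC)CC)c(CO[Si](C)(C)C(C)(C)C)c1 | intermediate
17 | 2-[(tert-butyldimethylsilyloxy)methyl]-4-methoxy-6-[(3-methylbut-2-en-1-yl)oxy]phenol | COc1cc(OCC=C(C)C)c(O)c(CO[Si](C)(C)C(C)(C)C)c1 | intermediate
18 | 3-bromo-5-methylphenol | Cc1cc(O)cc(Br)c1 | starting material
19 | 1-bromo-3-(methoxymethoxy)-5-methylbenzene | COCOc1cc(C)cc(Br)c1 | intermediate
20 | [2-bromo-6-(methoxymethoxy)-4-methylphenyl]lithium (not isolated) | [Li]c1c(Br)cc(C)cc1OCOC | intermediate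
21 | methyl 2-bromo-6-(methoxymethoxy)-4-methylbenzoate | COCOc1cc(C)cc(Br)c1C(=O)OC | intermediate
22 | methyl 2-{2-[(tert-butyldimethylsilyloxy)methyl]-4-methoxy-6-[(3-methylbut-2-en-1-yl)oxy]phenoxy}-6-(methoxymethoxy)-4-methylbenzoate | COCOc1cc(C)cc(Oc2c(CO[Si](C)(C)C(C)(C)C)cc(OC)cc2OCC=C(C)C)c1C(=O)OC | intermediate
23 | methyl 2-hydroxy-6-{2-(hydroxymethyl)-4-methoxy-6-[(3-methylbut-2-en-1-yl)oxy]phenoxy}-4-methylbenzoate | COC(=O)c1c(O)cc(C)cc1Oc1c(CO)cc(OC)cc1OCC=C(C)C | target

**Step count and risks**

Total step count: 13. Longest linear sequence: 10 steps (squaric acid 3 to target 23 through steps 2, 3, 4, 5, 6, 7, 8, 9, 12, 13).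

Steps most likely to fail:

1. Step 7 (ring expansion). A [3,3] shift of the prenyl vinylogous ester, or capture and oligomerisation of the dienylketene, may outrun the 4π opening/6π closure sequence if the ring opens only at higher temperature. The fallback builds the ring B phenol by classical aromatic substitution. It sets out from prenyl bromide 5 and commercial 4-methoxybenzene-1,2-diol. Mono-O-alkylation (K2CO3, 1 equiv, acetone, rt) should favour the more acidic hydroxyl meta to the methoxy group and give 4-methoxy-2-[(3-methylbut-2-en-1-yl)oxy]phenol F1, the regioisomer being removed by chromatography. Magnesium-mediated ortho-formylation (MgCl2, Et3N, paraformaldehyde, MeCN, reflux) at the only free ortho position gives 2-hydroxy-5-methoxy-3-[(3-methylbut-2-en-1-yl)oxy]benzaldehyde F2. Reduction with NaBH4 (MeOH, 0 °C) gives 2-(hydroxymethyl)-4-methoxy-6-[(3-methylbut-2-en-1-yl)oxy]phenol F3. Selective silylation of the primary hydroxyl (TBSCl, 1.0 equiv, imidazole, CH2Cl2, 0 °C) comes back to the route at phenol 17.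

2. Step 12 (Ullmann coupling). C–O bond formation at the di-ortho-substituted phenoxide may be slow, so that hydrodebromination of 21, ester cleavage by phenoxide or loss of silanolate from the ortho-silyloxymethyl phenoxide takes over. The fallback replaces copper coupling by nucleophilic aromatic substitution on an aldehyde-activated aryl fluoride. It sets out from phenol 17 and commercial 3-fluoro-5-methylphenol. The phenol is protected (MOMCl, iPr2NEt) to 1-fluoro-3-(methoxymethoxy)-5-methylbenzene F4. Lithiation between fluorine and the MOM ether (n-BuLi, THF, −78 °C) and DMF quench give 2-fluoro-6-(methoxymethoxy)-4-methylbenzaldehyde F5. Displacement of fluoride by the phenoxide of 17 (K2CO3, DMF, 90 °C) gives 2-{2-[(tert-butyldimethylsilyloxy)methyl]-4-methoxy-6-[(3-methylbut-2-en-1-yl)oxy]phenoxy}-6-(methoxymethoxy)-4-methylbenzaldehyde F6. Pinnick oxidation (NaClO2, NaH2PO4, 2-methylbut-2-ene, t-BuOH/H2O) gives the corresponding benzoic acid F7. Methylation of the carboxylate (MeI, K2CO3, DMF) comes back to the route at 22.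

3. Step 13 (global deprotection). Acid may ionise the aryl prenyl ether or add across its alkene while the MOM acetal is being cleaved. The fallback exchanges the acid-labile MOM group for an allyl group before any prenyl ether is present. It sets out from 21. Methanolic HCl gives methyl 2-bromo-6-hydroxy-4-methylbenzoate F8. Allylation (allyl bromide, K2CO3, acetone) gives methyl 2-(allyloxy)-6-bromo-4-methylbenzoate F9. The copper coupling of step 12 with 17 gives methyl 2-(allyloxy)-6-{2-[(tert-butyldimethylsilyloxy)methyl]-4-methoxy-6-[(3-methylbut-2-en-1-yl)oxy]phenoxy}-4-methylbenzoate F10. Buffered fluoride (TBAF/AcOH, THF) gives methyl 2-(allyloxy)-6-{2-(hydroxymethyl)-4-methoxy-6-[(3-methylbut-2-en-1-yl)oxy]phenoxy}-4-methylbenzoate F11. Pd(PPh3)4 (zerovalent palladium) with morpholine in THF at rt then removes the allyl group, the trisubstituted prenyl ether ionising far more slowly, and the sequence ends at target 23.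

Further compounds
F1 | step 7 | 4-methoxy-2-[(3-methylbut-2-en-1-yl)oxy]phenol | COc1ccc(O)c(OCC=C(C)C)c1
F2 | step 7 | 2-hydroxy-5-methoxy-3-[(3-methylbut-2-en-1-yl)oxy]benzaldehyde | O=Cc1cc(OC)cc(OCC=C(C)C)c1O
F3 | step 7 | 2-(hydroxymethyl)-4-methoxy-6-[(3-methylbut-2-en-1-yl)oxy]phenol | OCc1cc(OC)cc(OCC=C(C)C)c1O
F4 | step 12 | 1-fluoro-3-(methoxymethoxy)-5-methylbenzene | COCOc1cc(C)cc(F)c1
F5 | step 12 | 2-fluoro-6-(methoxymethoxy)-4-methylbenzaldehyde | COCOc1cc(C)cc(F)c1C=O
F6 | step 12 | 2-{2-[(tert-butyldimethylsilyloxy)methyl]-4-methoxy-6-[(3-methylbut-2-en-1-yl)oxy]phenoxy}-6-(methoxymethoxy)-4-methylbenzaldehyde | COCOc1cc(C)cc(Oc2c(CO[Si](C)(C)C(C)(C)C)cc(OC)cc2OCC=C(C)C)c1C=O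
F7 | step 12 | 2-{2-[(tert-butyldimethylsilyloxy)methyl]-4-methoxy-6-[(3-methylbut-2-en-1-yl)oxy]phenoxy}-6-(methoxymethoxy)-4-methylbenzoic acid | COCOc1cc(C)cc(Oc2c(CO[Si](C)(C)C(C)(C)C)cc(OC)cc2OCC=C(C)C)c1C(=O)O
F8 | step 13 | methyl 2-bromo-6-hydroxy-4-methylbenzoate | COC(=O)c1c(O)cc(C)cc1Br
F9 | step 13 | methyl 2-(allyloxy)-6-bromo-4-methylbenzoate | COC(=O)c1c(OCC=C)cc(C)cc1Br
F10 | step 13 | methyl 2-(allyloxy)-6-{2-[(tert-butyldimethylsilyloxy)methyl]-4-methoxy-6-[(3-methylbut-2-en-1-yl)oxy]phenoxy}-4-methylbenzoate | COC(=O)c1c(OCC=C)cc(C)cc1Oc1c(CO[Si](C)(C)C(C)(C)C)cc(OC)cc1OCC=C(C)C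
F11 | step 13 | methyl 2-(allyloxy)-6-{2-(hydroxymethyl)-4-methoxy-6-[(3-methylbut-2-en-1-yl)oxy]phenoxy}-4-methylbenzoate | COC(=O)c1c(OCC=C)cc(C)cc1Oc1c(CO)cc(OC)cc1OCC=C(C)C
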